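**Retrosynthetic overview**
1. Feature: ring B holds three adjacent stereocentres, C8 (CH–CH3), C9 (quaternary, CH3 and ArCH2) and C10 (ring-fusion CH). The two methyls are cis and the ArCH2 carbon is cis to H-10, which is the pattern left by an aryl (E)-2-methylbut-2-enoyl ketone adding through an exo transition state.
2. Key disconnection: C7–C8 and C9–C10. Ring B comes from a [4+2] addition of the aryl tigloyl ketone to an enantiopure 2-vinylcyclohex-2-enyl silyl ether, and the C4 silyloxy group of the diene fixes the absolute sense.
3. C5 methyl: a β-face cyclopropane is steered by a 7β-hydroxyl (allylic oxidation, then reduction). It is opened as a cyclopropylcarbinyl radical in the same Barton–McCombie step that turns ArCH(O) into ArCH2.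
4. Ring A end game from the C4 ketone: acetone aldol and dehydration (C3=CMe2), methylenation, α-face hydroboration (sets C4), transfer of the boron-bound carbon onto bromoacetate, then deprotection.
5. Ring order: the arene and ring A are bought in (a phenol and cyclohexenone). Ring B is the only ring built, and it is closed in the cycloaddition.

Key step: step 8

Numbering: clerodane-type locants are used. Ring A = C1, C2, C3, C4, C5, C10; ring B = C5, C6, C7, C8, C9, C10; C11 = benzylic carbon on C9. β is the face of the C5, C8 and C9 methyl groups of the target and α is the face of H-10. Ar = 5-methoxy-2-(methoxymethoxy)-3-methylphenyl.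
Remark on the chemistry: an oxygen at C4 cannot steer CH2 to the β face of C5=C6, because its axial α epimer points to the wrong face and its equatorial β epimer lies in the plane of the double bond. The C4 silyl ether therefore serves only as stereochemical relay and latent ketone, and the directing hydroxyl is placed at C7, where axial means β.
Remark on protection: the phenol is carried as its methoxymethyl ether, because the route contains an allylic C–H oxidation and a catalytic hydrogenation that a benzyl ether would not survive.

**Step 1**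
Reactants: 1 4-methoxy-2-methylphenol
Product: 2 4-methoxy-1-(methoxymethoxy)-2-methylbenzene
Conditions: MOMCl, i-Pr2NEt, CH2Cl2, 0 °C → rt
Reagents that add atoms: chloromethyl methyl ether, COCCl
Why: O-alkylation of the phenol (acetal protection) should be clean, and the new group later directs the lithiation and is inert to the oxidation, radical and hydrogenation steps.

**Step 2**
Reactants: 2 4-methoxy-1-(methoxymethoxy)-2-methylbenzene; 3 tiglaldehyde ((E)-2-methylbut-2-enal)
Product: 5 (E)-1-[5-methoxy-2-(methoxymethoxy)-3-methylphenyl]-2-methylbut-2-en-1-ol, via aryllithium 4 (not isolated)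
Conditions: n-BuLi, TMEDA, THF, 0 °C; then 3, −78 °C → 0 °C; H2O
Reagents that add atoms: n-butyllithium, [Li]CCCC (its lithium stays only in 4)
Why: In this directed ortho-metalation and 1,2-addition, the OCH2OCH3 group is the strongest director and has only one free ortho position, so the aryllithium forms there and adds to the aldehyde carbonyl without touching the E double bond; the racemic carbinol centre is erased in step 3.

**Step 3**
Reactants: 5 (E)-1-aryl-2-methylbut-2-en-1-ol
Product: 6 aryl tigloyl ketone, (E)-1-[5-methoxy-2-(methoxymethoxy)-3-methylphenyl]-2-methylbut-2-en-1-one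
Conditions: MnO2, CH2Cl2, rt
Reagents that add atoms: none
Why: MnO2 oxidation of a doubly activated (allylic and benzylic) alcohol is mild enough to leave the E geometry and the acetal untouched.

**Step 4**
Reactants: 7 cyclohex-2-en-1-one
Product: 8 2-iodocyclohex-2-en-1-one
Conditions: I2, pyridine, CH2Cl2, 0 °C → rt
Reagents that add atoms: iodine, II
Why: This is α-iodination of an enone by a Baylis–Hillman-type sequence of conjugate addition of pyridine, iodination of the enolate and loss of pyridine.

**Step 5**
Reactants: 8 2-iodocyclohex-2-en-1-one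
Product: 9 (S)-2-iodocyclohex-2-en-1-ol
Conditions: (3aR)-1-methyl-3,3-diphenyltetrahydro-1H,3H-pyrrolo[1,2-c][1,3,2]oxazaborole (10 mol %), BH3·SMe2, THF, −20 °C; MeOH, then H2O
Reagents that add atoms: none
Why: In this Corey–Bakshi–Shibata reduction the iodoalkenyl arm acts as the large group and the ring CH2 as the small one, so the (R)-catalyst should deliver hydride to the face that gives the (S)-carbinol.

**Step 6**
Reactants: 9 (S)-2-iodocyclohex-2-en-1-ol
Product: 10 (S)-tert-butyl[(2-iodocyclohex-2-en-1-yl)oxy]dimethylsilane
Conditions: TBSCl, imidazole, DMF, rt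
Reagents that add atoms: tert-butyldimethylsilyl chloride, CC(C)(C)[Si](C)(C)Cl
Why: Standard silylation of a secondary allylic alcohol leaves the stereocentre untouched.

**Step 7**
Reactants: 10 (S)-2-iodocyclohexenyl TBS ether
Product: 11 (S)-tert-butyl[(2-ethenylcyclohex-2-en-1-yl)oxy]dimethylsilane (diene)
Conditions: CH2=CHSnBu3, PdCl2(MeCN)2 (5 mol %), DMF, rt
Reagents that add atoms: tributyl(vinyl)stannane, C=C[Sn](CCCC)(CCCC)CCCC
Why: Stille coupling of a reactive alkenyl iodide runs at room temperature under neutral conditions, so the allylic silyl ether and its configuration should be kept.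

**Step 8**
Reactants: 6 aryl tigloyl ketone; 11 (S)-2-vinylcyclohex-2-enyl TBS ether
Product: 12 octalin aryl ketone (C5=C6; C9 with β-CH3 and α-aroyl; C8 β-CH3; H-10 α; C4 α-OTBS)
Conditions: Al(OC6H3-2,6-Ph2)3 (1.2 equiv), 11 (1.5 equiv), toluene, −78 °C → 0 °C; aqueous work-up
Reagents that add atoms: none
Why: The aluminium aryloxide binds the ketone oxygen of 6 and lowers the enone LUMO, and 6 then adds to the s-cis diene of 11 in a concerted but asynchronous [4+2] cycloaddition, the closest known reaction type being Lewis acid promoted Diels–Alder additions of 1-vinylcyclohexenes to α-methyl enones and enals with exo control by very bulky aluminium aryloxides. Ring B is closed as a six-membered ring by intermolecular [4+2] closure, with the C7–C8 and C9–C10 bonds formed in the same step and the new double bond ending at C5=C6. C8 and C9 are fixed relative to each other by suprafacial addition with retention of the E geometry, which keeps the two methyl groups cis. C10 is fixed relative to C9 by the exo placement of the aroyl group, favoured by the α-methyl group and by the wall of phenyl rings around the complexed carbonyl that does not fit under the diene, so the aroyl carbon ends cis to H-10. The absolute sense comes from C4 of 11, whose silyloxy group is held pseudoaxial by strain against the vinyl group and screens the α face, so 6 adds to the β face. Ortho regiochemistry is also needed and is secured because the unsubstituted vinyl CH2 (C7), the least hindered terminus with the largest HOMO coefficient, bonds first to the β-carbon of the enone and leaves C10 to bond to the acyl-bearing carbon.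

**Step 9**
Reactants: 12 octalin aryl ketone
Product: 13 7-oxo octalin aryl ketone (C5=C6–C7=O enone)
Conditions: Rh2(caprolactamate)4 (1 mol %), t-BuOOH (70 % in H2O), 1,2-dichloroethane, 40 °C
Reagents that add atoms: tert-butyl hydroperoxide, CC(C)(C)OO
Why: This radical allylic C–H oxidation of a trisubstituted ring olefin (the type used for 7-oxidation of Δ5 steroids) should attack secondary C7, because C4–H lies in the nodal plane of the π bond, C10–H is tertiary and shielded by quaternary C9, and the aroyl group blocks C11 and deactivates the arene.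

**Step 10**
Reactants: 13 7-oxo octalin aryl ketone
Product: 14 7β-allylic alcohol
Conditions: LiBH(s-Bu)3, THF, −78 °C; H2O
Reagents that add atoms: none
Why: In this 1,2-reduction of a β,β-disubstituted cyclohexenone by a bulky trialkylborohydride, the axial 9β-methyl closes the β face of C7 and the reagent prefers equatorial approach, so hydride enters from the α face and the new hydroxyl is β and pseudoaxial, while the neopentyl aryl ketone is too hindered to react.

**Step 11**
Reactants: 14 7β-allylic alcohol
Product: 15 5β,6β-methylene (cyclopropane) 7β-alcohol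
Conditions: Et2Zn, CH2I2, CH2Cl2, −10 °C → rt
Reagents that add atoms: diiodomethane, ICI
Why: In this hydroxyl-directed Simmons–Smith cyclopropanation (Furukawa variant) the zinc alkoxide of the pseudoaxial 7β-hydroxyl delivers CH2 to its own face of the adjacent C5=C6 bond, which sets C5 with the new carbon β and trans to H-10 against the steric bias of the 9β-methyl group.

**Step 12**
Reactants: 15 cyclopropane 7β-alcohol
Product: 16 C7,C11-diol (C11 epimers)
Conditions: LiAlH4, THF, 0 °C → 50 °C
Reagents that add atoms: none
Why: The small, powerful LiAlH4 should reduce the non-enolisable aryl tert-alkyl ketone, and the C11 configuration is of no consequence because this oxygen is removed in step 14.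

**Step 13**
Reactants: 16 C7,C11-diol
Product: 17 bis(S-methyl xanthate)
Conditions: NaN(SiMe3)2, THF, −78 °C; CS2; MeI, → rt
Reagents that add atoms: carbon disulfide, S=C=S; iodomethane, CI
Why: Xanthate formation through the sodium alkoxides (first half of the Barton–McCombie deoxygenation) suits hindered neopentyl-type carbinols, and neither xanthate has a syn β-hydrogen for Chugaev elimination.

**Step 14**
Reactants: 17 bis(S-methyl xanthate)
Product: 18 5β-methyl Δ6(7)-octalin with ArCH2 on C9
Conditions: Bu3SnH, AIBN, toluene, 110 °C
Reagents that add atoms: none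
Why: This Barton–McCombie deoxygenation is coupled with cyclopropylcarbinyl radical ring opening, in which the C7 radical cleaves the exocyclic C6–CH2 bond that overlaps best with its orbital, so the CH2 stays on C5 and becomes the β-methyl group without change at C5, while the C11 xanthate is reduced to ArCH2 in the same operation.

**Step 15**
Reactants: 18 5β-methyl Δ6(7)-octalin
Product: 19 trans-decalin 4α-TBS ether
Conditions: H2 (1 atm), Pd/C, EtOAc, rt
Reagents that add atoms: none
Why: Catalytic hydrogenation removes the only C=C bond, a cis-disubstituted ring olefin, forms no stereocentre and leaves the acetal, silyl ether and arene untouched.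

**Step 16**
Reactants: 19 trans-decalin 4α-TBS ether
Product: 20 trans-decalin 4α-alcohol
Conditions: Bu4NF, THF, 60 °C
Reagents that add atoms: none
Why: Fluoride-induced desilylation is driven by the Si–F bond, with warming planned because the axial ether sits next to quaternary C5.

**Step 17**
Reactants: 20 trans-decalin 4α-alcohol
Product: 21 trans-decalin 4-ketone
Conditions: Dess–Martin periodinane, CH2Cl2, rt
Reagents that add atoms: none
Why: Dess–Martin oxidation of a hindered secondary alcohol is essentially neutral, so the protected electron-rich arene and the acetal should survive.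

**Step 18**
Reactants: 21 trans-decalin 4-ketone
Product: 24 acetone aldol adduct (3-(2-hydroxypropan-2-yl)-4-ketone), via lithium enolate 22 (not isolated), via chlorozinc enolate 23 (not isolated)
Conditions: LiN(i-Pr)2, THF, −78 °C; ZnCl2; acetone, −78 → −40 °C; aq. NH4Cl
Reagents that add atoms: acetone, CC(C)=O; lithium diisopropylamide, CC(C)[N-]C(C)C.[Li+] (lithium only in 22); zinc chloride, [Zn+2].[Cl-].[Cl-] (zinc and chlorine only in 23)
Why: In this directed aldol addition C5 is quaternary, so only C3 can be deprotonated, and the zinc aldolate is stabilised by chelation against retro-aldol and proton transfer; the C3 configuration is erased in step 19.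

**Step 19**
Reactants: 24 acetone aldol adduct
Product: 26 3-isopropylidene-4-ketone, via tertiary mesylate 25 (not isolated)
Conditions: MsCl, Et3N, CH2Cl2, 0 °C; then DBU, rt
Reagents that add atoms: methanesulfonyl chloride, CS(=O)(=O)Cl (its atoms stay only in 25)
Why: Mesylation through sulfene followed by E1cB elimination through the C3 enolate places the double bond in conjugation with the ketone.

**Step 20**
Reactants: 26 3-isopropylidene-4-ketone
Product: 27 3-isopropylidene-4-methylene diene
Conditions: Cp2TiMe2, toluene, 75 °C
Reagents that add atoms: dimethyltitanocene, C[Ti](C)(C1C=CC=C1)C1C=CC=C1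
Why: In this Petasis methylenation the non-basic Cp2Ti=CH2 reacts by [2+2] addition and cycloreversion from the open α face of the carbonyl, which avoids the dienolate formation and deconjugation that a basic ylide could cause in this hindered enone.

**Step 21**
Reactants: 27 3-isopropylidene-4-methylene diene
Product: 29 MOM-protected methyl ester, via B-alkyl-9-BBN 28 (not isolated)
Conditions: 9-BBN, THF, 65 °C; then BrCH2CO2Me, KOt-Bu, t-BuOH/THF, 0 °C → rt
Reagents that add atoms: methyl bromoacetate, COC(=O)CBr; 9-borabicyclo[3.3.1]nonane, [H]B1C2CCCC1CCC2 (its atoms stay only in 28)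
Why: Hydroboration is followed by organoborane alkylation of an α-bromo ester enolate (ate complex, 1,2-shift of the primary alkyl group with loss of bromide, protonolysis), and 9-BBN should take only the 1,1-disubstituted C4=CH2 bond of the twisted diene, with boron on CH2 and hydrogen on C4 from the α face opposite the axial 5β-methyl, which sets C4 with the side chain β (equatorial).

**Step 22**
Reactants: 29 MOM-protected methyl ester
Product: 30 phenol methyl ester
Conditions: HCl (cat.), MeOH, 40 °C
Reagents that add atoms: none
Why: Acid-catalysed acetal exchange cleaves the crowded aryl methoxymethyl ether under conditions too mild to protonate the tetrasubstituted olefin, and methanol matches the ester.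

**Step 23**
Reactants: 30 phenol methyl ester
Product: 31 target acid CNP0299684.2
Conditions: LiOH, THF/MeOH/H2O, rt, argon; then dilute HCl
Reagents that add atoms: lithium hydroxide, [Li+].[OH-]
Why: Saponification of an unhindered primary-chain methyl ester touches no stereocentre, since none is α to the carboxyl group, and exclusion of air protects the phenolate.

**Compound list**
1 | 4-methoxy-2-methylphenol | COc1ccc(O)c(C)c1 | starting material
2 | 4-methoxy-1-(methoxymethoxy)-2-methylbenzene | COCOc1ccc(OC)cc1C | intermediate
3 | tiglaldehyde | C/C=C(\C)C=O | starting material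
4 | [5-methoxy-2-(methoxymethoxy)-3-methylphenyl]lithium | COCOc1c([Li])cc(OC)cc1C | intermediate
5 | (E)-1-aryl-2-methylbut-2-en-1-ol (racemic carbinol) | COCOc1c(C)cc(OC)cc1C(O)/C(C)=C/C | intermediate
6 | aryl tigloyl ketone | COCOc1c(C)cc(OC)cc1C(=O)/C(C)=C/C | intermediate
7 | cyclohex-2-en-1-one | O=C1C=CCCC1 | starting material
8 | 2-iodocyclohex-2-en-1-one | O=C1CCCC=C1I | intermediate
9 | (S)-2-iodocyclohex-2-en-1-ol | IC1=CCCC[C@@H]1O | intermediate
10 | (S)-2-iodocyclohex-2-enyl TBS ether | IC1=CCCC[C@@H]1O[Si](C)(C)C(C)(C)C | intermediate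
11 | (S)-2-vinylcyclohex-2-enyl TBS ether | C=CC1=CCCC[C@@H]1O[Si](C)(C)C(C)(C)C | intermediate
12 | octalin aryl ketone (Diels–Alder adduct) | COCOc1c(C)cc(OC)cc1C(=O)[C@]2(C)[C@H]3CCC[C@H](O[Si](C)(C)C(C)(C)C)C3=CC[C@H]2C | intermediate
13 | 7-oxo octalin aryl ketone | COCOc1c(C)cc(OC)cc1C(=O)[C@]2(C)[C@H]3CCC[C@H](O[Si](C)(C)C(C)(C)C)C3=CC(=O)[C@H]2C | intermediate
14 | 7β-allylic alcohol | COCOc1c(C)cc(OC)cc1C(=O)[C@]2(C)[C@H]3CCC[C@H](O[Si](C)(C)C(C)(C)C)C3=C[C@@H](O)[C@H]2C | intermediate
15 | 5β,6β-methylene 7β-alcohol | COCOc1c(C)cc(OC)cc1C(=O)[C@]2(C)[C@H]3CCC[C@H](O[Si](C)(C)C(C)(C)C)[C@@]34C[C@H]4[C@@H](O)[C@H]2C | intermediate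
16 | C7,C11-diol (C11 epimers) | COCOc1c(C)cc(OC)cc1C(O)[C@]2(C)[C@H]3CCC[C@H](O[Si](C)(C)C(C)(C)C)[C@@]34C[C@H]4[C@@H](O)[C@H]2C | intermediate
17 | bis(S-methyl xanthate) | COCOc1c(C)cc(OC)cc1C(OC(=S)SC)[C@]2(C)[C@H]3CCC[C@H](O[Si](C)(C)C(C)(C)C)[C@@]34C[C@H]4[C@@H](OC(=S)SC)[C@H]2C | intermediate
18 | 5β-methyl Δ6(7)-octalin | COCOc1c(C)cc(OC)cc1C[C@]2(C)[C@H]3CCC[C@H](O[Si](C)(C)C(C)(C)C)[C@]3(C)C=C[C@H]2C | intermediate
19 | trans-decalin 4α-TBS ether | COCOc1c(C)cc(OC)cc1C[C@]2(C)[C@H]3CCC[C@H](O[Si](C)(C)C(C)(C)C)[C@]3(C)CC[C@H]2C | intermediate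
20 | trans-decalin 4α-alcohol | COCOc1c(C)cc(OC)cc1C[C@]2(C)[C@H]3CCC[C@H](O)[C@]3(C)CC[C@H]2C | intermediate
21 | trans-decalin 4-ketone | COCOc1c(C)cc(OC)cc1C[C@]2(C)[C@H]3CCCC(=O)[C@]3(C)CC[C@H]2C | intermediate
22 | lithium enolate (C3=C4) | COCOc1c(C)cc(OC)cc1C[C@]2(C)[C@H]3CCC=C(O[Li])[C@]3(C)CC[C@H]2C | intermediate
23 | chlorozinc enolate (C3=C4) | COCOc1c(C)cc(OC)cc1C[C@]2(C)[C@H]3CCC=C(O[Zn]Cl)[C@]3(C)CC[C@H]2C | intermediate
24 | acetone aldol adduct (C3 configuration of no consequence) | COCOc1c(C)cc(OC)cc1C[C@]2(C)[C@H]3CCC(C(C)(C)O)C(=O)[C@]3(C)CC[C@H]2C | intermediate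
25 | tertiary mesylate | COCOc1c(C)cc(OC)cc1C[C@]2(C)[C@H]3CCC(C(C)(C)OS(C)(=O)=O)C(=O)[C@]3(C)CC[C@H]2C | intermediate
26 | 3-isopropylidene-4-ketone | COCOc1c(C)cc(OC)cc1C[C@]2(C)[C@H]3CCC(=C(C)C)C(=O)[C@]3(C)CC[C@H]2C | intermediate
27 | 3-isopropylidene-4-methylene diene | COCOc1c(C)cc(OC)cc1C[C@]2(C)[C@H]3CCC(=C(C)C)C(=C)[C@]3(C)CC[C@H]2C | intermediate
28 | B-alkyl-9-BBN (C4 side chain β) | COCOc1c(C)cc(OC)cc1C[C@]2(C)[C@H]3CCC(=C(C)C)[C@@H](CB4C5CCCC4CCC5)[C@]3(C)CC[C@H]2C | intermediate
29 | MOM-protected methyl ester | COCOc1c(C)cc(OC)cc1C[C@]2(C)[C@H]3CCC(=C(C)C)[C@@H](CCC(=O)OC)[C@]3(C)CC[C@H]2C | intermediate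
30 | phenol methyl ester | COc1cc(C)c(O)c(C[C@]2(C)[C@H]3CCC(=C(C)C)[C@@H](CCC(=O)OC)[C@]3(C)CC[C@H]2C)c1 | intermediate
31 | CNP0299684.2 | COc1cc(C)c(O)c(C[C@]2(C)[C@H]3CCC(=C(C)C)[C@@H](CCC(=O)O)[C@]3(C)CC[C@H]2C)c1 | target

**Step count and risks**

Total step count: 23. Longest linear sequence: 20 steps (steps 4–23, from cyclohex-2-en-1-one).

Steps most likely to fail:

1. **Step 8 (key step).** The trisubstituted, sterically twisted aryl enone may be activated too weakly. The diene could then oligomerise or lose its silyloxy group before cycloaddition, and exo and facial control may erode. The fallback sets out from diene 11 and tiglaldehyde 3. The smaller and more electrophilic enal is used as dienophile under the same aluminium aryloxide to give the exo octalin carbaldehyde F1. Aryllithium 4 is added to this neopentyl aldehyde to give the benzylic carbinol F2, and Dess–Martin oxidation brings the material back to 12.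

2. **Step 9.** Hydrogen abstraction may lack site selectivity (C10 against C7), or may extend to the aryl methyl and acetal C–H bonds. The fallback sets out from 12 and avoids C–H abstraction altogether. m-Chloroperbenzoic acid gives the 5,6-epoxide F3, whose configuration does not matter. Sodium phenylselenide (from PhSeSePh and NaBH4) opens it at secondary C6 to the hydroxy selenide F4. H2O2 gives the selenoxide F5, which eliminates towards C7 to the tertiary allylic alcohol F6. Pyridinium chlorochromate then effects the Babler–Dauben oxidative 1,3-transposition and returns to enone 13.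

3. **Step 21.** Transfer of the hindered, β-branched alkyl group from boron to the bromoacetate enolate may be slow. Migration of a ring B–C bond of the bicyclononane, or self-condensation of the bromo ester, could then take over. The fallback sets out from borane 28 and forms the C–C bond by substitution instead. NaOH/H2O2 gives the primary alcohol F7, and an Appel reaction (I2, PPh3, imidazole) gives the iodide F8. Sodium dimethyl malonate in DMF gives the malonate F9, and Krapcho demethoxycarbonylation (LiCl, wet DMSO, heat) returns to 29.

**Further compounds**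
F1 | step 8 | exo octalin carbaldehyde | O=C[C@]1(C)[C@H]2CCC[C@H](O[Si](C)(C)C(C)(C)C)C2=CC[C@H]1C
F2 | step 8 | benzylic carbinol (C11 epimers) | COCOc1c(C)cc(OC)cc1C(O)[C@]2(C)[C@H]3CCC[C@H](O[Si](C)(C)C(C)(C)C)C3=CC[C@H]2C
F3 | step 9 | 5,6-epoxide | COCOc1c(C)cc(OC)cc1C(=O)[C@]2(C)[C@H]3CCC[C@H](O[Si](C)(C)C(C)(C)C)C34OC4C[C@H]2C
F4 | step 9 | 5-hydroxy-6-phenylselanyl compound | COCOc1c(C)cc(OC)cc1C(=O)[C@]2(C)[C@H]3CCC[C@H](O[Si](C)(C)C(C)(C)C)C3(O)C([Se]c4ccccc4)C[C@H]2C
F5 | step 9 | selenoxide | COCOc1c(C)cc(OC)cc1C(=O)[C@]2(C)[C@H]3CCC[C@H](O[Si](C)(C)C(C)(C)C)C3(O)C([Se](=O)c4ccccc4)C[C@H]2C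
F6 | step 9 | tertiary allylic alcohol (C5–OH, C6=C7) | COCOc1c(C)cc(OC)cc1C(=O)[C@]2(C)[C@H]3CCC[C@H](O[Si](C)(C)C(C)(C)C)C3(O)C=C[C@H]2C
F7 | step 21 | primary alcohol | COCOc1c(C)cc(OC)cc1C[C@]2(C)[C@H]3CCC(=C(C)C)[C@@H](CO)[C@]3(C)CC[C@H]2C
F8 | step 21 | primary iodide | COCOc1c(C)cc(OC)cc1C[C@]2(C)[C@H]3CCC(=C(C)C)[C@@H](CI)[C@]3(C)CC[C@H]2C
F9 | step 21 | dimethyl malonate derivative | COCOc1c(C)cc(OC)cc1C[C@]2(C)[C@H]3CCC(=C(C)C)[C@@H](CC(C(=O)OC)C(=O)OC)[C@]3(C)CC[C@H]2C
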